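**Retrosynthetic overview**
Locants: the ring is numbered as 7-oxabicyclo[4.1.0]heptane. C1 is the methyl-bearing oxirane carbon, C2 the ketone, C3 the ester-bearing CH, C4 the CH carrying the side chain, C5 the CH2, C6 the oxirane CH, and O7 the oxirane oxygen. The side chain is C1' (=CH2), C2', C3' (C=O), C4'=C5', C6'.
Last step: one palladium/CO cascade disconnects C3–C4 (ring closure), C2'–C3' and C3'–C4' together. This leads back to an open-chain allenyl epoxy ketone that already carries the tiglate, carbon monoxide, and (E)-4-iodo-2-methylbut-3-en-2-ol.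
Enabling feature: the array C2(=O)–C3–C4–C2'(=C1'H2)–C3'(=O) is what a ketone enolate leaves behind when it captures a 2-acyl-π-allyl unit made from an allene. The oxirane ring (C1, C6, O7) holds C2 and C5 cis and eclipsed, so C3 and C4 lie within bonding distance, and quaternary C1 lets the ketone enolise only toward C3.
The cyclisation precursor comes from a diazoketone and tiglic acid. The diazoketone comes from the glycidic acid, and this from Katsuki–Sharpless epoxidation of a Z-allylic alcohol made by Z-selective Wittig olefination of an allenyl ylide with silyloxyacetone.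
Ring order: oxirane first (step 6, the source of all absolute stereochemistry), cyclohexanone last (step 12).

Key step: step 12

Assumption: the tertiary alcohol of the vinyl iodide is carried unprotected, since tertiary alcohols are not acylated by acylpalladium species under carbonate conditions.

Step 1
Reactants: 1 but-3-yn-1-ol
Product: 3 penta-3,4-dien-1-ol, via propargylic amine 2 (not isolated)
Conditions: (CH2O)n, iPr2NH, CuI (0.5 equiv), dioxane, reflux
Reagents that add atoms: formaldehyde (from paraformaldehyde) C=O; diisopropylamine CC(C)NC(C)C (atoms kept only in 2)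
Why: Crabbé allene homologation, in which a copper-mediated Mannich condensation gives 2 and an intramolecular hydride shift from an isopropyl C–H expels the imine and leaves the terminal allene, with no stereocentre formed.

Step 2
Reactants: 3 penta-3,4-dien-1-ol
Product: 4 5-iodopenta-1,2-diene
Conditions: PPh3, I2, imidazole, CH2Cl2, 0 °C to rt (3 added last)
Reagents that add atoms: iodine II
Why: Appel-type iodination by SN2 displacement of the alkoxyphosphonium ion at a primary carbon, the allene being spared because the iodine is bound to the phosphine before the alcohol is added.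

Step 3
Reactants: 4 5-iodopenta-1,2-diene
Product: 5 (penta-3,4-dien-1-yl)triphenylphosphonium iodide
Conditions: PPh3, MeCN, reflux
Reagents that add atoms: triphenylphosphine c1ccc(cc1)P(c1ccccc1)c1ccccc1
Why: Simple SN2 quaternisation of a phosphine by an unhindered primary iodide, conditions under which a terminal allene is inert.

Step 4
Reactants: 5 (penta-3,4-dien-1-yl)triphenylphosphonium iodide; 6 1-[(tert-butyldimethylsilyl)oxy]propan-2-one
Product: 8 tert-butyl(dimethyl){[(2Z)-2-methylhepta-2,5,6-trien-1-yl]oxy}silane, via phosphonium ylide 7 (not isolated)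
Conditions: KN(SiMe3)2, THF, −78 °C; then 6, −78 °C to rt
Reagents that add atoms: none
Why: Wittig olefination of a non-stabilised, lithium-free ylide with an α-silyloxy methyl ketone, a pairing known to give under kinetic control the Z-trisubstituted allylic ether with CH2OSi cis to the chain.

Step 5
Reactants: 8 tert-butyl(dimethyl){[(2Z)-2-methylhepta-2,5,6-trien-1-yl]oxy}silane
Product: 9 (2Z)-2-methylhepta-2,5,6-trien-1-ol
Conditions: Bu4NF, THF, 0 °C
Reagents that add atoms: none
Why: Fluoride-induced desilylation driven by the Si–F bond, which touches neither the alkene geometry nor the allene.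

Step 6
Reactants: 9 (2Z)-2-methylhepta-2,5,6-trien-1-ol
Product: 10 [(2R,3S)-3-(buta-2,3-dien-1-yl)-2-methyloxiran-2-yl]methanol
Conditions: Ti(OiPr)4 (10 mol %), D-(−)-diethyl tartrate (12 mol %), tBuOOH (decane), 4 Å MS, CH2Cl2, −20 °C
Reagents that add atoms: tert-butyl hydroperoxide CC(C)(C)OO
Why: Katsuki–Sharpless asymmetric epoxidation, in which the titanium-bound allylic alkoxide confines oxygen transfer to the allylic C=C (the allene is not touched), D-(−)-tartrate selects the face that gives the (2R,3S) epoxide, and the Z geometry is translated stereospecifically into the cis relation of CH2OH and the allenylmethyl chain.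

Step 7
Reactants: 10 [(2R,3S)-3-(buta-2,3-dien-1-yl)-2-methyloxiran-2-yl]methanol
Product: 12 (2S,3S)-3-(buta-2,3-dien-1-yl)-2-methyloxirane-2-carboxylic acid, via epoxy aldehyde 11 (not isolated)
Conditions: TEMPO (20 mol %), PhI(OAc)2 (2.2 equiv), MeCN/H2O 1:1, rt
Reagents that add atoms: water O
Why: Oxoammonium (TEMPO/PhI(OAc)2) oxidation of a primary alcohol through the aldehyde hydrate to the acid, mild enough for epoxide and allene, with no epimerisable centre because the α-carbon is quaternary (the descriptor at that carbon changes only through priority).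

Step 8
Reactants: 12 (2S,3S)-3-(buta-2,3-dien-1-yl)-2-methyloxirane-2-carboxylic acid
Product: 14 1-[(2S,3S)-3-(buta-2,3-dien-1-yl)-2-methyloxiran-2-yl]-2-diazoethan-1-one, via mixed anhydride 13 (not isolated)
Conditions: iBuOCOCl, N-methylmorpholine, THF, −20 °C; then Me3SiCHN2 (hexanes), MeCN, 0 °C to rt
Reagents that add atoms: trimethylsilyldiazomethane C[Si](C)(C)C=[N+]=[N-]; isobutyl chloroformate CC(C)COC(=O)Cl (atoms kept only in 13)
Why: Arndt–Eistert-type acylation of a diazoalkane by a mixed carbonic anhydride, a known entry to α,β-epoxy diazomethyl ketones from glycidic acids that leaves both oxirane centres untouched.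

Step 9
Reactants: 14 1-[(2S,3S)-3-(buta-2,3-dien-1-yl)-2-methyloxiran-2-yl]-2-diazoethan-1-one; 15 tiglic acid
Product: 16 2-[(2S,3S)-3-(buta-2,3-dien-1-yl)-2-methyloxiran-2-yl]-2-oxoethyl (2E)-2-methylbut-2-enoate
Conditions: 15 (3 equiv), Rh2(OAc)4 (1 mol %), CH2Cl2, rt, slow addition of 14
Reagents that add atoms: none
Why: Rhodium-carbenoid O–H insertion of a carboxylic acid into an α-diazoketone, which installs the tiglate with its E geometry intact and is favoured over intramolecular carbene capture by the excess acid and the slow addition.

Step 10
Reactants: 17 2-methylbut-3-yn-2-ol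
Product: 18 (3E)-2-methyl-4-(tributylstannyl)but-3-en-2-ol
Conditions: Bu3SnH, PdCl2(PPh3)2 (2 mol %), THF, 0 °C to rt
Reagents that add atoms: tributyltin hydride CCCC[SnH](CCCC)CCCC
Why: Palladium-catalysed syn-hydrostannation of a terminal alkyne, in which the bulky tertiary carbinol steers tin to the terminal carbon and syn addition fixes the E geometry.

Step 11
Reactants: 18 (3E)-2-methyl-4-(tributylstannyl)but-3-en-2-ol
Product: 19 (3E)-4-iodo-2-methylbut-3-en-2-ol
Conditions: I2, CH2Cl2, 0 °C
Reagents that add atoms: iodine II
Why: Iododestannylation of a vinylstannane, an electrophilic ipso substitution that proceeds with retention of the E geometry.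

Step 12
Reactants: 16 2-[(2S,3S)-3-(buta-2,3-dien-1-yl)-2-methyloxiran-2-yl]-2-oxoethyl (2E)-2-methylbut-2-enoate; 19 (3E)-4-iodo-2-methylbut-3-en-2-ol
Product: 22 (1S,3S,4S,6S)-4-[(4E)-6-hydroxy-6-methyl-3-oxohepta-1,4-dien-2-yl]-1-methyl-2-oxo-7-oxabicyclo[4.1.0]heptan-3-yl (2E)-2-methylbut-2-enoate (target), via acylpalladium iodide 20 (not isolated), via 2-acylallylpalladium iodide 21 (not isolated)
Conditions: 19 (1.3 equiv), CO (1 atm), Pd2(dba)3 (2.5 mol %), P(2-furyl)3 (10 mol %), Cs2CO3 (1.5 equiv), THF, 45 °C, slow addition of 16
Reagents that add atoms: carbon monoxide [C-]#[O+]; palladium (from Pd2(dba)3) [Pd] (kept only in 20 and 21)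
Why: Proposed new method: zerovalent palladium inserts into the C–I bond of 19 with retention of the E geometry, CO insertion gives acylpalladium iodide 20, and 20 adds to the allene of 16 with the acyl carbon going to the central allene carbon, so that the 2-acyl-π-allyl complex 21 already holds C3'=O, the latent C2'=C1'H2 unit and an electrophilic C4; carbonate then deprotonates the α-acyloxy ketone at C3 and the enolate carbon attacks C4 with release of zerovalent palladium and iodide. The closest known reaction type is the palladium-catalysed carbonylation/allene insertion/π-allyl capture cascade of aryl and vinyl iodides with amine, phenoxide, sulfinate or malonate nucleophiles; new here are the tethered, only weakly acidic α-acyloxy ketone as the carbon nucleophile and the closure of a carbocycle. The one ring closed is the cyclohexanone, by an allowed 6-(enolendo)-exo-trig attack on the substituted allyl terminus, preferred over 8-endo attack at the CH2 terminus by ring size and because C4 is the enone β-carbon in the η1 form of 21. C4 is controlled by the oxirane: the two allyl faces of 21 interconvert by η3-η1-η3 slippage at the CH2 terminus, C2, C1, C6 and C5 are held coplanar by the cis-epoxide, and closure should run through the half-chair in which C4 rises on the face opposite O7, where the forming bond is staggered against C6–H and clear of the oxygen lone pairs, with the dienone arm pseudo-equatorial, which places this arm cis to O7 as required. C3 is under thermodynamic control, because the α-acyloxy ketone epimerises under the carbonate conditions to the equatorial ester trans to the C4 arm, an axial ester being pressed against O7. The step needs CO insertion before allene insertion, allene insertion before acylation of the enolate, and C- rather than O-allylation; these are secured by the CO atmosphere, by the strong π-binding of the allene together with the low stationary enolate concentration from a weak heterogeneous base and slow addition of 16, and by the softness of the allyl terminus, an O-allyl enol ether being itself a 2-acylallyl electrophile that zerovalent palladium re-ionises.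

**Compound list**
1 | but-3-yn-1-ol | C#CCCO | starting material
2 | 5-[di(propan-2-yl)amino]pent-3-yn-1-ol | CC(C)N(C(C)C)CC#CCCO | intermediate
3 | penta-3,4-dien-1-ol | C=C=CCCO | intermediate
4 | 5-iodopenta-1,2-diene | C=C=CCCI | intermediate
5 | (penta-3,4-dien-1-yl)triphenylphosphonium iodide | C=C=CCC[P+](c1ccccc1)(c1ccccc1)c1ccccc1.[I-] | intermediate
6 | 1-[(tert-butyldimethylsilyl)oxy]propan-2-one | CC(=O)CO[Si](C)(C)C(C)(C)C | starting material
7 | (penta-3,4-dien-1-ylidene)triphenylphosphorane | C=C=CCC=P(c1ccccc1)(c1ccccc1)c1ccccc1 | intermediate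
8 | tert-butyl(dimethyl){[(2Z)-2-methylhepta-2,5,6-trien-1-yl]oxy}silane | C=C=CC/C=C(C)\CO[Si](C)(C)C(C)(C)C | intermediate
9 | (2Z)-2-methylhepta-2,5,6-trien-1-ol | C=C=CC/C=C(C)\CO | intermediate
10 | [(2R,3S)-3-(buta-2,3-dien-1-yl)-2-methyloxiran-2-yl]methanol | C=C=CC[C@@H]1O[C@]1(C)CO | intermediate
11 | (2S,3S)-3-(buta-2,3-dien-1-yl)-2-methyloxirane-2-carbaldehyde | C=C=CC[C@@H]1O[C@]1(C)C=O | intermediate
12 | (2S,3S)-3-(buta-2,3-dien-1-yl)-2-methyloxirane-2-carboxylic acid | C=C=CC[C@@H]1O[C@]1(C)C(=O)O | intermediate
13 | (2S,3S)-3-(buta-2,3-dien-1-yl)-2-methyloxirane-2-carboxylic 2-methylpropyl carbonic anhydride | C=C=CC[C@@H]1O[C@]1(C)C(=O)OC(=O)OCC(C)C | intermediate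
14 | 1-[(2S,3S)-3-(buta-2,3-dien-1-yl)-2-methyloxiran-2-yl]-2-diazoethan-1-one | C=C=CC[C@@H]1O[C@]1(C)C(=O)C=[N+]=[N-] | intermediate
15 | tiglic acid, (2E)-2-methylbut-2-enoic acid | C/C=C(\C)C(=O)O | starting material
16 | 2-[(2S,3S)-3-(buta-2,3-dien-1-yl)-2-methyloxiran-2-yl]-2-oxoethyl (2E)-2-methylbut-2-enoate | C=C=CC[C@@H]1O[C@]1(C)C(=O)COC(=O)/C(C)=C/C | intermediate
17 | 2-methylbut-3-yn-2-ol | CC(C)(O)C#C | starting material
18 | (3E)-2-methyl-4-(tributylstannyl)but-3-en-2-ol | CCCC[Sn](CCCC)(CCCC)/C=C/C(C)(C)O | intermediate
19 | (3E)-4-iodo-2-methylbut-3-en-2-ol | CC(C)(O)/C=C/I | intermediate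
20 | [(2E)-4-hydroxy-4-methylpent-2-enoyl]palladium iodide (phosphine ligands omitted) | CC(C)(O)/C=C/C(=O)[Pd]I | intermediate
21 | 2-acyl-π-allylpalladium iodide from 16 and 20, drawn as the η1 form bound at the CH2 terminus (phosphine ligands omitted; syn/anti forms and both faces interconvert) | CC(C)(O)/C=C/C(=O)C(C[Pd]I)=CC[C@@H]1O[C@]1(C)C(=O)COC(=O)/C(C)=C/C | intermediate
22 | (1S,3S,4S,6S)-4-[(4E)-6-hydroxy-6-methyl-3-oxohepta-1,4-dien-2-yl]-1-methyl-2-oxo-7-oxabicyclo[4.1.0]heptan-3-yl (2E)-2-methylbut-2-enoate | C=C(C(=O)/C=C/C(C)(C)O)[C@@H]1C[C@@H]2O[C@]2(C)C(=O)[C@H]1OC(=O)/C(C)=C/C | target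

**Step count**
Total step count: 12. Longest linear sequence: 10 (steps 1–9 and 12).

**Steps most likely to fail**

Step 12. The risks are:
- acylation of the enolate by the acylpalladium species before allene insertion;
- β-hydride loss from the π-allyl complex;
- O-allylation;
- poor facial selectivity at C4.

The fallback sets out from 16 and 19 and comes back at 22. It cuts the cascade into two operations of known type. First, 16, 19 and CO are combined under Pd2(dba)3/PPh3 with PhSO2Na in place of the carbonate base. This is the established carbonylation/allene insertion/sulfinate capture sequence, in which the soft external nucleophile attacks the unsubstituted allyl terminus while the ketone stays a spectator. It should give the allyl phenyl sulfone F1. Then Cs2CO3 in MeCN at 0 °C should close the C3–C4 bond without palladium. The ketone enolate adds intramolecularly (Michael) to the enone β-carbon and benzenesulfinate is lost by β-elimination (SN2' overall). This regenerates the exocyclic methylene and leads to 22.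

Step 9. Capture of the rhodium carbenoid by the nearby allene C=C or by the oxirane oxygen may outrun O–H insertion. The fallback sets out from 12 and comes back at 16, avoiding diazo and carbene chemistry altogether. Acid 12 is activated as before to 13 and treated with MeNHOMe·HCl and N-methylmorpholine to give the Weinreb amide F2. Chloromethyllithium, generated from ICH2Cl and MeLi·LiBr in THF at −78 °C in the presence of F2, should give the α-chloroketone F3. SN2 displacement of chloride by 15 under Cs2CO3 in DMF should then give 16.

Step 6. Slow turnover and eroded facial selectivity are typical of Z-configured trisubstituted allylic alcohols. The fallback sets out from 10 of insufficient enantiomeric purity and comes back at 10, relying on crystallisation instead of catalyst selectivity. Acylation with 3,5-dinitrobenzoyl chloride (Et3N, DMAP, CH2Cl2) gives the 3,5-dinitrobenzoate F4. This ester is recrystallised to raise the enantiomeric purity and then cleaved with K2CO3 in MeOH at 0 °C.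

**Further compounds**
F1 | step 12 | 2-[(2S,3S)-3-{(2Z,5E)-3-[(benzenesulfonyl)methyl]-7-hydroxy-7-methyl-4-oxoocta-2,5-dien-1-yl}-2-methyloxiran-2-yl]-2-oxoethyl (2E)-2-methylbut-2-enoate | CC(C)(O)/C=C/C(=O)/C(CS(=O)(=O)c1ccccc1)=C/C[C@@H]1O[C@]1(C)C(=O)COC(=O)/C(C)=C/C
F2 | step 9 | (2S,3S)-3-(buta-2,3-dien-1-yl)-N-methoxy-N,2-dimethyloxirane-2-carboxamide | C=C=CC[C@@H]1O[C@]1(C)C(=O)N(C)OC
F3 | step 9 | 1-[(2S,3S)-3-(buta-2,3-dien-1-yl)-2-methyloxiran-2-yl]-2-chloroethan-1-one | C=C=CC[C@@H]1O[C@]1(C)C(=O)CCl
F4 | step 6 | [(2R,3S)-3-(buta-2,3-dien-1-yl)-2-methyloxiran-2-yl]methyl 3,5-dinitrobenzoate | C=C=CC[C@@H]1O[C@]1(C)COC(=O)c1cc(cc(c1)[N+](=O)[O-])[N+](=O)[O-]
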